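**Plan**

1. Retrosynthesis: the furan-2(5H)-one is opened at C2–C3 (carbonyl carbon to α-carbon), which leaves the carbonyl carbon on O1 as an N-methoxy-N-methylcarbamate and C3 as a (Z)-iodoalkene. The sp3–sp2 bond between the CH2CH2 arm on chromene C2 and the trisubstituted alkene is then cut to give vinylchromene 8 and iodoalkene 17. Compound 17 is cut between the carbinol carbon and its CH2 (propargylation of an ynal), and 8 at O1–C2 and the C3=C4 unsaturation (back to an o-alkenylphenol).
2. Forward: the pyran ring is closed first by a Wacker-type cyclisation and dehydrogenated to the 2H-chromene, the chain is joined by B-alkyl Suzuki–Miyaura coupling, and the furanone ring is closed last, followed only by desilylation of the phenol.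
3. Enabling feature: in the furanone ring, C3 bears only carbon substituents and lies cis across C3=C4 to the C5–O1 bond. A (Z)-alkenyllithium at C3 therefore has its in-plane sp2 lobe three atoms from a carbonyl carbon held on O1 and closes the five-membered ring 5-exo-trig. The N(OMe)Me group is the helper: it stores the closed ring as a chelated lithium alkoxide and leaves on acid work-up.
4. Stereochemistry: chromene C2 (R) comes from ligand-controlled oxypalladation. Furanone C5 (R) comes from chiral phosphoric acid-catalysed propargylboration, and its C–O bond is never broken afterwards. The E alkene comes from syn-carboalumination and stereoretentive coupling, the Z iodoalkene from anti-hydroalumination.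

Key step: step 13

Remark: the catalyst antipodes named in steps 4 and 8 are those expected, by analogy with simpler o-alkenylphenols and with aryl and alkenyl aldehydes, to give the configurations drawn, and both alkene isomers of 6 are taken to converge on (S)-7.

**Route**

Step 1
Reactants: 1 2-methylbenzene-1,4-diol
Product: 2 2-methyl-4-(triisopropylsilyloxy)phenol
Conditions: i-Pr3SiCl (1.0 equiv), imidazole, DMF, 0 °C
Reagents that add atoms: triisopropylsilyl chloride, CC(C)[Si](Cl)(C(C)C)C(C)C
Why: Silylation with the bulky chlorosilane should occur at the hydroxyl remote from the ring methyl group, which is the less hindered one, the regioisomer and the bis-silyl ether being removed by chromatography.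

Step 2
Reactants: 2 2-methyl-4-(triisopropylsilyloxy)phenol
Product: 3 2-bromo-6-methyl-4-(triisopropylsilyloxy)phenol
Conditions: NBS (1.0 equiv), i-Pr2NH (10 mol%), CH2Cl2, 0 °C
Reagents that add atoms: N-bromosuccinimide, O=C1CCC(=O)N1Br
Why: Amine-mediated electrophilic ortho-bromination of a phenol should be regioselective because the free hydroxyl is the strongest director, its para position is blocked and only one ortho position is open.

Step 3
Reactants: 3 2-bromo-6-methyl-4-(triisopropylsilyloxy)phenol; 4 3-methylpenta-1,3-diene (E/Z mixture)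
Product: 6 2-methyl-6-(3-methylpent-3-en-1-yl)-4-(triisopropylsilyloxy)phenol (E/Z mixture), via alkylborane 5 (not isolated)
Conditions: 4 (2.4 equiv), 9-BBN (1.6 equiv), THF, 0 °C to rt; then 3, Pd(OAc)2 (5 mol%), SPhos (10 mol%), 3 M aq. K3PO4, THF, 50 °C
Reagents that add atoms: none
Why: 9-BBN hydroborates the monosubstituted terminus of the diene anti-Markovnikov and leaves the trisubstituted alkene alone, and the primary alkylborane then undergoes B-alkyl Suzuki–Miyaura coupling with the aryl bromide.

Step 4
Reactants: 6 2-methyl-6-(3-methylpent-3-en-1-yl)-4-(triisopropylsilyloxy)phenol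
Product: 7 (2S)-2-ethenyl-2,8-dimethyl-6-(triisopropylsilyloxy)chromane
Conditions: Pd(OCOCF3)2 (10 mol%), (S,S)-Bn-BOXAX (20 mol%), p-benzoquinone (4 equiv), MeOH, 60 °C
Reagents that add atoms: none
Why: In this enantioselective Wacker-type oxidative cyclisation the phenol adds 6-exo-trig to the trisubstituted alkene bound to the chiral divalent palladium bis(oxazoline) complex, which selects the alkene face and so sets the quaternary C2, and β-hydride elimination towards the methyl group leaves the vinyl group.

Step 5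
Reactants: 7 (2S)-2-ethenyl-2,8-dimethyl-6-(triisopropylsilyloxy)chromane
Product: 8 (2R)-2-ethenyl-2,8-dimethyl-6-(triisopropylsilyloxy)-2H-chromene
Conditions: DDQ (1.3 equiv), dry 1,4-dioxane, 80 °C
Reagents that add atoms: none
Why: DDQ dehydrogenation of a chromane proceeds by hydride abstraction at benzylic C4 (cation stabilised by the ring oxygen) and loss of a C3 proton, leaving the quaternary C2 untouched (the descriptor changes only because C3 now outranks vinyl).

Step 6
Reactants: 9 5-bromo-2-methylpent-2-ene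
Product: 10 6-methylhept-5-en-1-yne
Conditions: LiC≡CH·H2NCH2CH2NH2 (1.2 equiv), DMSO, 10 °C to rt
Reagents that add atoms: lithium acetylide ethylenediamine complex, [Li]C#C.NCCN
Why: SN2 alkylation of lithium acetylide by a primary homoallylic bromide.

Step 7
Reactants: 10 6-methylhept-5-en-1-yne
Product: 13 7-methyloct-6-en-2-ynal, via lithium acetylide 11 (not isolated), via lithium hemiaminal alkoxide 12 (not isolated)
Conditions: n-BuLi (1.05 equiv), THF, −78 °C; DMF (2 equiv), −78 to 0 °C; inverse quench into cold aq. KH2PO4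
Reagents that add atoms: N,N-dimethylformamide, CN(C)C=O
Why: Formylation of the lithium acetylide with DMF gives a hemiaminal alkoxide, and the buffered inverse quench releases the ynal without conjugate addition of dimethylamine.

Step 8
Reactants: 13 7-methyloct-6-en-2-ynal
Product: 15 (4R)-10-methylundec-9-ene-1,5-diyn-4-ol, via boronate ester 14 (not isolated)
Conditions: allenylboronic acid pinacol ester (1.5 equiv), (R)-TRIP (5 mol%), 4 Å molecular sieves, toluene, 0 °C; aq. work-up
Reagents that add atoms: allenylboronic acid pinacol ester, C=C=CB1OC(C)(C)C(C)(C)O1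
Why: In this chiral phosphoric acid-catalysed propargylboration the allenylboronate reacts by SE2' through a six-membered transition state in which the acid binds the boronate oxygen and the formyl hydrogen, so the catalyst selects the aldehyde face and sets the carbinol centre as R.

Step 9
Reactants: 15 (4R)-10-methylundec-9-ene-1,5-diyn-4-ol
Product: 17 (1E,4R)-1-iodo-2,10-dimethylundeca-1,9-dien-5-yn-4-ol, via alkenylalane 16 (not isolated)
Conditions: Me3Al (3.5 equiv), Cp2ZrCl2 (0.3 equiv), CH2Cl2, 0 °C to rt; I2 (1.2 equiv), THF, −30 °C; aq. K2CO3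
Reagents that add atoms: trimethylaluminium, C[Al](C)C; iodine, [I][I]
Why: Zirconium-catalysed syn-carboalumination (Negishi) of the terminal alkyne puts methyl on the internal and aluminium on the terminal carbon, iodinolysis with retention gives the (E)-iodoalkene, and the internal alkyne should react much more slowly.

Step 10
Reactants: 8 (2R)-2-ethenyl-2,8-dimethyl-6-(triisopropylsilyloxy)-2H-chromene; 17 (1E,4R)-1-iodo-2,10-dimethylundeca-1,9-dien-5-yn-4-ol
Product: 19 (3E,6R)-1-[(2R)-2,8-dimethyl-6-(triisopropylsilyloxy)-2H-chromen-2-yl]-4,12-dimethyltrideca-3,11-dien-7-yn-6-ol, via alkylborane 18 (not isolated)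
Conditions: 8, 9-BBN (1.3 equiv), THF, rt; then 3 M aq. K3PO4, 17, PdCl2(dppf) (5 mol%), AsPh3 (10 mol%), THF/DMF, rt
Reagents that add atoms: none
Why: 9-BBN adds to the monosubstituted vinyl group far faster than to the styrene-like ring alkene, residual borane is destroyed by the aqueous base before 17 is added, and B-alkyl Suzuki–Miyaura coupling with the iodoalkene proceeds with retention of the E geometry.

Step 11
Reactants: 19 (3E,6R)-1-[(2R)-2,8-dimethyl-6-(triisopropylsilyloxy)-2H-chromen-2-yl]-4,12-dimethyltrideca-3,11-dien-7-yn-6-ol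
Product: 21 (3E,6R,7Z)-1-[(2R)-2,8-dimethyl-6-(triisopropylsilyloxy)-2H-chromen-2-yl]-8-iodo-4,12-dimethyltrideca-3,7,11-trien-6-ol, via alkenylaluminate 20 (not isolated)
Conditions: NaAlH2(OCH2CH2OCH3)2 (2.5 equiv), THF, 0 °C to rt; EtOAc, −78 °C; I2 (1.5 equiv), THF, −78 °C
Reagents that add atoms: iodine, [I][I]
Why: Hydroxyl-directed anti-hydroalumination of the propargylic alcohol delivers hydride to the proximal and aluminium to the distal alkyne carbon within a five-membered alkoxyaluminate, and iodinolysis with retention gives the (Z)-3-iodoallylic alcohol.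

Step 12
Reactants: 21 (3E,6R,7Z)-1-[(2R)-2,8-dimethyl-6-(triisopropylsilyloxy)-2H-chromen-2-yl]-8-iodo-4,12-dimethyltrideca-3,7,11-trien-6-ol
Product: 23 (3E,6R,7Z)-1-[(2R)-2,8-dimethyl-6-(triisopropylsilyloxy)-2H-chromen-2-yl]-8-iodo-4,12-dimethyltrideca-3,7,11-trien-6-yl N-methoxy-N-methylcarbamate, via lithium alkoxide 22 (not isolated)
Conditions: LiN(SiMe3)2 (1.05 equiv), THF, −78 °C; ClC(O)N(OMe)Me (1.3 equiv), −78 to 0 °C
Reagents that add atoms: N-methoxy-N-methylcarbamoyl chloride, CON(C)C(Cl)=O
Why: O-Acylation of the lithium alkoxide by the carbamoyl chloride places the future lactone carbonyl carbon on the ring oxygen without touching the C–O bond of the stereocentre.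

Step 13
Reactants: 23 (3E,6R,7Z)-1-[(2R)-2,8-dimethyl-6-(triisopropylsilyloxy)-2H-chromen-2-yl]-8-iodo-4,12-dimethyltrideca-3,7,11-trien-6-yl N-methoxy-N-methylcarbamate
Product: 26 (5R)-5-{(2E)-5-[(2R)-2,8-dimethyl-6-(triisopropylsilyloxy)-2H-chromen-2-yl]-2-methylpent-2-en-1-yl}-3-(4-methylpent-3-en-1-yl)furan-2(5H)-one, via alkenyllithium 24 (not isolated), via cyclic lithium alkoxide 25 (not isolated)
Conditions: t-BuLi (2.0 equiv), Et2O/pentane, −95 °C, 15 min; AcOH (3 equiv), −95 °C; then 0.5 M aq. citric acid, THF, rt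
Reagents that add atoms: none
Why: Iodine–lithium exchange on the (Z)-iodoalkene, which is much faster than addition of t-BuLi to the carbamate, gives alkenyllithium 24 with retention, and its sp2 carbanion, held cis to the C5–O1 bond, adds to the carbamate carbonyl to form the C2–C3 bond. The closest known reaction type is the Parham cyclisation, that is halogen–metal exchange followed by intramolecular acyl substitution on a carbonic acid derivative (an anionic 1,4 O-to-C carbamoyl transfer). The furanone ring closes in the 5-exo-trig mode with the C3=C4 double bond inside the ring. No stereocentre of the product is created: C5 keeps its R configuration because its C–O bond is never broken, and the hemiaminal carbon of 25 becomes the trigonal carbonyl on work-up. The step needs chemoselectivity (exchange before attack on the carbamate, no proton abstraction at C5) and protection of the base-sensitive butenolide; the Z geometry and the exact two equivalents of t-BuLi at −95 °C should secure the first, and the N-methoxy-N-methyl group the second, since it chelates lithium so that the product is stored as alkoxide 25 until the acid quench expels N,O-dimethylhydroxylamine.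

Step 14
Reactants: 26 (5R)-5-{(2E)-5-[(2R)-2,8-dimethyl-6-(triisopropylsilyloxy)-2H-chromen-2-yl]-2-methylpent-2-en-1-yl}-3-(4-methylpent-3-en-1-yl)furan-2(5H)-one
Product: 27 (5R)-5-{(2E)-5-[(2R)-6-hydroxy-2,8-dimethyl-2H-chromen-2-yl]-2-methylpent-2-en-1-yl}-3-(4-methylpent-3-en-1-yl)furan-2(5H)-one (2'-epi-tuberatolide B)
Conditions: Bu4NF/AcOH (1:1, 1.5 equiv), THF, 0 °C
Reagents that add atoms: none
Why: Fluoride cleaves the aryl silyl ether, and the acetic acid buffer keeps the medium non-basic so that the C5 hydrogen of the furanone is not removed.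

**Compound list**

1 | 2-methylbenzene-1,4-diol | Cc1cc(O)ccc1O | starting material
2 | 2-methyl-4-(triisopropylsilyloxy)phenol | Cc1cc(O[Si](C(C)C)(C(C)C)C(C)C)ccc1O | intermediate
3 | 2-bromo-6-methyl-4-(triisopropylsilyloxy)phenol | Cc1cc(O[Si](C(C)C)(C(C)C)C(C)C)cc(Br)c1O | intermediate
4 | 3-methylpenta-1,3-diene (E/Z mixture) | C=CC(C)=CC | starting material
5 | 9-(3-methylpent-3-en-1-yl)-9-borabicyclo[3.3.1]nonane | CC=C(C)CCB1C2CCCC1CCC2 | intermediate (not isolated)
6 | 2-methyl-6-(3-methylpent-3-en-1-yl)-4-(triisopropylsilyloxy)phenol (E/Z mixture) | CC=C(C)CCc1cc(O[Si](C(C)C)(C(C)C)C(C)C)cc(C)c1O | intermediate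
7 | (2S)-2-ethenyl-2,8-dimethyl-6-(triisopropylsilyloxy)chromane | C=C[C@]1(C)CCc2cc(O[Si](C(C)C)(C(C)C)C(C)C)cc(C)c2O1 | intermediate
8 | (2R)-2-ethenyl-2,8-dimethyl-6-(triisopropylsilyloxy)-2H-chromene | C=C[C@]1(C)C=Cc2cc(O[Si](C(C)C)(C(C)C)C(C)C)cc(C)c2O1 | intermediate
9 | 5-bromo-2-methylpent-2-ene | CC(C)=CCCBr | starting material
10 | 6-methylhept-5-en-1-yne | CC(C)=CCCC#C | intermediate
11 | (6-methylhept-5-en-1-yn-1-yl)lithium | CC(C)=CCCC#C[Li] | intermediate (not isolated)
12 | lithium 1-(dimethylamino)-7-methyloct-6-en-2-yn-1-olate | CC(C)=CCCC#CC(O[Li])N(C)C | intermediate (not isolated)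
13 | 7-methyloct-6-en-2-ynal | CC(C)=CCCC#CC=O | intermediate
14 | 2-{[(4R)-10-methylundec-9-ene-1,5-diyn-4-yl]oxy}-4,4,5,5-tetramethyl-1,3,2-dioxaborolane | C#CC[C@@H](OB1OC(C)(C)C(C)(C)O1)C#CCCC=C(C)C | intermediate (not isolated)
15 | (4R)-10-methylundec-9-ene-1,5-diyn-4-ol | C#CC[C@@H](O)C#CCCC=C(C)C | intermediate
16 | [(1E,4R)-4-(dimethylalumanyloxy)-2,10-dimethylundeca-1,9-dien-5-yn-1-yl]dimethylalumane | C[Al](C)/C=C(C)/C[C@@H](O[Al](C)C)C#CCCC=C(C)C | intermediate (not isolated)
17 | (1E,4R)-1-iodo-2,10-dimethylundeca-1,9-dien-5-yn-4-ol | [I]/C=C(C)/C[C@@H](O)C#CCCC=C(C)C | intermediate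
18 | 9-{2-[(2R)-2,8-dimethyl-6-(triisopropylsilyloxy)-2H-chromen-2-yl]ethyl}-9-borabicyclo[3.3.1]nonane | B1(CC[C@]2(C)C=Cc3cc(O[Si](C(C)C)(C(C)C)C(C)C)cc(C)c3O2)C4CCCC1CCC4 | intermediate (not isolated)
19 | (3E,6R)-1-[(2R)-2,8-dimethyl-6-(triisopropylsilyloxy)-2H-chromen-2-yl]-4,12-dimethyltrideca-3,11-dien-7-yn-6-ol | CC(C)=CCCC#C[C@H](O)C/C(C)=C/CC[C@]1(C)C=Cc2cc(O[Si](C(C)C)(C(C)C)C(C)C)cc(C)c2O1 | intermediate
20 | sodium bis(2-methoxyethoxy)aluminate in which aluminium bridges O6 and C8 of 19 (five-membered oxaaluminole ring, hydrogen on C7 anti to aluminium) | [Na+].CC(C)=CCCC1=C[C@@H](C/C(C)=C/CC[C@]2(C)C=Cc3cc(O[Si](C(C)C)(C(C)C)C(C)C)cc(C)c3O2)O[Al-]1(OCCOC)OCCOC | intermediate (not isolated)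
21 | (3E,6R,7Z)-1-[(2R)-2,8-dimethyl-6-(triisopropylsilyloxy)-2H-chromen-2-yl]-8-iodo-4,12-dimethyltrideca-3,7,11-trien-6-ol | CC(C)=CCC/C([I])=C/[C@H](O)C/C(C)=C/CC[C@]1(C)C=Cc2cc(O[Si](C(C)C)(C(C)C)C(C)C)cc(C)c2O1 | intermediate
22 | lithium alkoxide of 21 | CC(C)=CCC/C([I])=C/[C@H](O[Li])C/C(C)=C/CC[C@]1(C)C=Cc2cc(O[Si](C(C)C)(C(C)C)C(C)C)cc(C)c2O1 | intermediate (not isolated)
23 | (3E,6R,7Z)-1-[(2R)-2,8-dimethyl-6-(triisopropylsilyloxy)-2H-chromen-2-yl]-8-iodo-4,12-dimethyltrideca-3,7,11-trien-6-yl N-methoxy-N-methylcarbamate | CC(C)=CCC/C([I])=C/[C@H](OC(=O)N(C)OC)C/C(C)=C/CC[C@]1(C)C=Cc2cc(O[Si](C(C)C)(C(C)C)C(C)C)cc(C)c2O1 | intermediate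
24 | 8-lithio analogue of 23 (lithium in place of iodine, same alkene geometry) | CC(C)=CCC/C([Li])=C/[C@H](OC(=O)N(C)OC)C/C(C)=C/CC[C@]1(C)C=Cc2cc(O[Si](C(C)C)(C(C)C)C(C)C)cc(C)c2O1 | intermediate (not isolated)
25 | lithium (5R)-5-{(2E)-5-[(2R)-2,8-dimethyl-6-(triisopropylsilyloxy)-2H-chromen-2-yl]-2-methylpent-2-en-1-yl}-2-[methoxy(methyl)amino]-3-(4-methylpent-3-en-1-yl)-2,5-dihydrofuran-2-olate (both C2 epimers) | CC(C)=CCCC1=C[C@@H](C/C(C)=C/CC[C@]2(C)C=Cc3cc(O[Si](C(C)C)(C(C)C)C(C)C)cc(C)c3O2)OC1(O[Li])N(C)OC | intermediate (not isolated)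
26 | (5R)-5-{(2E)-5-[(2R)-2,8-dimethyl-6-(triisopropylsilyloxy)-2H-chromen-2-yl]-2-methylpent-2-en-1-yl}-3-(4-methylpent-3-en-1-yl)furan-2(5H)-one | CC(C)=CCCC1=C[C@@H](C/C(C)=C/CC[C@]2(C)C=Cc3cc(O[Si](C(C)C)(C(C)C)C(C)C)cc(C)c3O2)OC1=O | intermediate
27 | (5R)-5-{(2E)-5-[(2R)-6-hydroxy-2,8-dimethyl-2H-chromen-2-yl]-2-methylpent-2-en-1-yl}-3-(4-methylpent-3-en-1-yl)furan-2(5H)-one (2'-epi-tuberatolide B) | CC(C)=CCCC1=C[C@@H](C/C(C)=C/CC[C@]2(C)C=Cc3cc(O)cc(C)c3O2)OC1=O | target

**Summary**

Total step count: 14. Longest linear sequence: 10 steps (steps 1–5 and 10–14).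

Steps most likely to fail:

Step 13. The alkyllithium may add to the carbamate carbonyl before halogen–lithium exchange is complete, or adduct 25 may open in the flask and take up a second equivalent of organolithium. The fallback sets out from iodo alcohol 21 and uses palladium-catalysed carbonylative lactonisation (PdCl2(PPh3)2, CO at 1 atm, K2CO3, THF, 40 °C). Zerovalent palladium inserts into the carbon–iodine bond, CO inserts, and the neighbouring hydroxyl captures the acylpalladium, so the ring then closes at oxygen. This should give 26 directly, where the route is rejoined; no new compound is made on the way (F0).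

Step 8. The small, rod-like alkynyl group of ynal 13 may be poorly discriminated by the catalyst, which would erode the facial selectivity of the propargylboration. The fallback sets out from 13. Barbier-type propargylation (Zn, propargyl bromide, THF, 0 °C) should give racemic 10-methylundec-9-ene-1,5-diyn-4-ol F1. Oxidation with Dess–Martin periodinane (NaHCO3, CH2Cl2, 0 °C) should give 10-methylundec-9-ene-1,5-diyn-4-one F2, which would be used at once because its doubly activated CH2 can isomerise to the allenyl ketone. Midland reduction with (R)-Alpine-borane (THF, rt), in which the alkynyl group acts as the small substituent, should then return the route to (R)-15.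

Step 5. Hydride abstraction at C4 may stall, or the electron-rich silyloxy arene may be over-oxidised by the quinone. The fallback sets out from 7. Benzylic oxidation (t-BuOOH, Rh2(cap)4 [dirhodium tetrakis(caprolactamate)], NaHCO3, 1,2-dichloroethane, 40 °C) should give (2S)-2-ethenyl-2,8-dimethyl-6-(triisopropylsilyloxy)chroman-4-one F3. Reduction with NaBH4 (MeOH, 0 °C) should give (2S)-2-ethenyl-2,8-dimethyl-6-(triisopropylsilyloxy)chroman-4-ol F4 as a mixture at C4. Acid-catalysed dehydration (p-TsOH, toluene, 60 °C) should then return the route to 8.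

Further compounds
F0 | step 13 | none | none
F1 | step 8 | racemic 10-methylundec-9-ene-1,5-diyn-4-ol | C#CCC(O)C#CCCC=C(C)C
F2 | step 8 | 10-methylundec-9-ene-1,5-diyn-4-one | C#CCC(=O)C#CCCC=C(C)C
F3 | step 5 | (2S)-2-ethenyl-2,8-dimethyl-6-(triisopropylsilyloxy)chroman-4-one | C=C[C@]1(C)CC(=O)c2cc(O[Si](C(C)C)(C(C)C)C(C)C)cc(C)c2O1
F4 | step 5 | (2S)-2-ethenyl-2,8-dimethyl-6-(triisopropylsilyloxy)chroman-4-ol (mixture at C4) | C=C[C@]1(C)CC(O)c2cc(O[Si](C(C)C)(C(C)C)C(C)C)cc(C)c2O1
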